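## Retrosynthetic overview

1. Target 25 ⇒ propynyl carbinol 24 by a Meyer–Schuster 1,3-oxygen shift (forms C9=O and the E C7=C8 bond); 24 ⇒ methyl ketone 21 + a propynyl nucleophile.
2. 21 ⇒ racemic tertiary propargylic acetate 17. Enantioselective C7–O bond formation (1,3-acyloxy transposition) gives an axially chiral dienyl allene that closes the carbocycle by 6π electrocyclisation; C1 comes from the axis, C6 from a kinetic protonation.
3. 17 ⇒ dienyl iodide 13 + pent-3-yn-2-one; 13 ⇒ 2-ethylpyranone 5 + (Z)-3-iodo-2-methylpropenal 9 (aldol, dehydration).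
4. 5 ⇒ 3,5-diketo ester 4 (C–O ring closure) ⇒ keto ester 1 + Weinreb amide 2.
5. Ring order: pyranone ring first (step 2), cyclohexadiene ring second (step 8).

Assumption: the SMILES is read as the (1S,6S) isomer with the pyranone on C1 and the oxopentenyl chain on C6 cis; locants are ring C1–C6 (C1 quaternary) and chain C7–C9, and the open-chain precursors carry the same locants (C5 bears the acetate in 17, C7 becomes the ketone carbon of 21).

## Route

Step 1
Reactants: 1 methyl 2-methyl-3-oxopentanoate; 2 N-methoxy-N-methylpropanamide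
Product: 4 methyl 2,4-dimethyl-3,5-dioxoheptanoate, via dilithium dienolate 3 (not isolated)
Conditions: LiN(iPr)2 (2.2 equiv), THF, −78 → 0 °C; then 2, −78 °C → rt
Reagents that add atoms: none
Why: The β-keto ester dianion is acylated at its γ-carbon by the Weinreb amide (Claisen-type acylation), and the chelated tetrahedral adduct prevents over-addition; the stereocentres are lost in step 2.

Step 2
Reactants: 4 methyl 2,4-dimethyl-3,5-dioxoheptanoate
Product: 5 2-ethyl-6-methoxy-3,5-dimethyl-4H-pyran-4-one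
Conditions: PPh3, CCl4, THF, rt
Reagents that add atoms: none
Why: Appel-type activation of the C5 enol as its oxyphosphonium salt lets the ester carbonyl oxygen close the ring (C–O bond formation) with loss of Ph3PO, and the ester methoxy group is kept as the 2-methoxy group of the γ-pyranone (dehydrative cyclisation of a 3,5-diketo ester).

Step 3
Reactants: 6 prop-2-yn-1-ol
Product: 8 (2Z)-3-iodo-2-methylprop-2-en-1-ol, via alkenylmagnesium alkoxide 7 (not isolated)
Conditions: MeMgBr (3 equiv), CuI (10 mol %), Et2O, −10 °C → rt; then I2, −78 → 0 °C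
Reagents that add atoms: methylmagnesium bromide, C[Mg]Br; iodine, II
Why: Alkoxide-directed, copper-catalysed anti-carbomagnesiation puts methyl on C2 and magnesium on C3 cis to the CH2O group (five-membered magnesacycle), and iodinolysis with retention gives the Z iodide.

Step 4
Reactants: 8 (2Z)-3-iodo-2-methylprop-2-en-1-ol
Product: 9 (2Z)-3-iodo-2-methylprop-2-enal
Conditions: MnO2, CH2Cl2, rt, dark
Reagents that add atoms: none
Why: Heterogeneous MnO2 oxidation of a primary allylic alcohol is neutral and leaves the Z vinyl iodide untouched (allylic oxidation).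

Step 5
Reactants: 5 2-ethyl-6-methoxy-3,5-dimethyl-4H-pyran-4-one; 9 (2Z)-3-iodo-2-methylprop-2-enal
Product: 11 2-[(4Z)-3-hydroxy-5-iodo-4-methylpent-4-en-2-yl]-6-methoxy-3,5-dimethyl-4H-pyran-4-one, via lithiated pyranone 10 (not isolated)
Conditions: LiN(SiMe3)2, THF, −78 °C; then 9, −78 °C
Reagents that add atoms: none
Why: The ethyl CH2 of 5 is vinylogously acidic, and its lithium trienolate adds to the aldehyde (vinylogous aldol addition); both new stereocentres are removed in step 6.

Step 6
Reactants: 11 2-[(4Z)-3-hydroxy-5-iodo-4-methylpent-4-en-2-yl]-6-methoxy-3,5-dimethyl-4H-pyran-4-one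
Product: 13 2-[(2E,4Z)-5-iodo-4-methylpenta-2,4-dien-2-yl]-6-methoxy-3,5-dimethyl-4H-pyran-4-one, via mesylate 12 (not isolated)
Conditions: MsCl, Et3N, CH2Cl2, 0 °C; then DBU, rt
Reagents that add atoms: none
Why: Mesylation and E1cB-type elimination through the pyranone-activated CH give the thermodynamically preferred E alkene (pyranone trans to the chain), while the Z vinyl iodide is unaffected.

Step 7
Reactants: 13 2-[(2E,4Z)-5-iodo-4-methylpenta-2,4-dien-2-yl]-6-methoxy-3,5-dimethyl-4H-pyran-4-one; 14 pent-3-yn-2-one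
Product: 17 racemic (5Z,7E)-8-(6-methoxy-3,5-dimethyl-4-oxo-4H-pyran-2-yl)-4,6-dimethylnona-5,7-dien-2-yn-4-yl acetate, via dienylmagnesium chloride 15 (not isolated), via chloromagnesium alkoxide 16 (not isolated)
Conditions: iPrMgCl·LiCl (1.05 equiv), THF, −40 °C; then 14, LaCl3·2LiCl (30 mol %), −78 → −20 °C; then Ac2O, DMAP (cat.), 0 °C → rt
Reagents that add atoms: acetic anhydride, CC(=O)OC(C)=O
Why: Iodine–magnesium exchange keeps the Z geometry, the alkenyl Grignard adds 1,2 to the ynone (lanthanum-promoted carbonyl addition), and the alkoxide is acetylated in the flask; the new carbinol centre is formed racemic, which is harmless because step 8 passes through a planar cation.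

Step 8
Reactants: 17 racemic (5Z,7E)-8-(6-methoxy-3,5-dimethyl-4-oxo-4H-pyran-2-yl)-4,6-dimethylnona-5,7-dien-2-yn-4-yl acetate
Product: 21 2-[(1S,6R)-6-acetyl-1,3,5-trimethylcyclohexa-2,4-dien-1-yl]-6-methoxy-3,5-dimethyl-4H-pyran-4-one, via allenyl acetate 18 (not isolated), via enol acetate 19 (not isolated), via lithium enolate 20 (not isolated)
Conditions: 3,3′-bis(2,4,6-triisopropylphenyl)-1,1′-binaphthyl-2,2′-diyl N-triflylphosphoramide (5 mol %, the enantiomer that delivers (1S,6R)-21), methylcyclohexane/toluene 4:1, −40 °C; then 2,6-lutidine (10 mol %), 40 °C; then MeLi (2.2 equiv), THF, −78 °C; then AcOH, −78 °C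
Reagents that add atoms: none
Why: Proposed new method: the chiral Brønsted acid ionises racemic 17 to an achiral dienyl-propargyl cation held in a contact ion pair with the phosphoramide anion and acetic acid, and the acetic acid returns to C7 on one face only, so both enantiomers of 17 converge on allenyl acetate 18 with the aR axis (a catalytic enantioconvergent 1,3-acyloxy transposition in which the C7–O bond is the enantio-determining bond, with the face chosen by the catalyst enantiomer); 18 is a (Z)-dienyl allene and, once the acid is neutralised, closes by thermal disrotatory 6π electrocyclisation far below the temperature a simple triene needs, the methyl on the allene terminus turning outward and the acetoxy group inward so that the axis is transferred to the quaternary centre C1 (S); MeLi then cleaves enol acetate 19 to enolate 20, and protonation at −78 °C on the face opposite the pyranone sets C6 (R, acetyl cis to pyranone); the closest known reactions are the AgBF4- or AuCl(PPh3)/AgSbF6-catalysed 1,3-acyloxy migration of tertiary propargylic esters to allenyl esters, the chiral-acid-catalysed enantioconvergent substitution of racemic tertiary propargylic alcohols to tetrasubstituted allenes with carbon and sulfur nucleophiles, and the 6π electrocyclisation of dienyl allenes with axis-to-centre chirality transfer.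

Step 9
Reactants: 21 2-[(1S,6R)-6-acetyl-1,3,5-trimethylcyclohexa-2,4-dien-1-yl]-6-methoxy-3,5-dimethyl-4H-pyran-4-one; 22 1-propynylmagnesium bromide
Product: 24 2-[(1S,6R)-6-(2-hydroxypent-3-yn-2-yl)-1,3,5-trimethylcyclohexa-2,4-dien-1-yl]-6-methoxy-3,5-dimethyl-4H-pyran-4-one, via propynylcerium dichloride 23 (not isolated)
Conditions: CeCl3 (anhydrous), THF, −78 °C; then 21, −78 °C
Reagents that add atoms: none
Why: The weakly basic organocerium reagent adds to the methyl ketone without enolising the acidic, doubly activated C6–H, so C1 and C6 are untouched (organocerium carbonyl addition); the new carbinol centre forms as a mixture and is destroyed in step 10.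

Step 10
Reactants: 24 2-[(1S,6R)-6-(2-hydroxypent-3-yn-2-yl)-1,3,5-trimethylcyclohexa-2,4-dien-1-yl]-6-methoxy-3,5-dimethyl-4H-pyran-4-one
Product: 25 2-methoxy-3,5-dimethyl-6-[(1S,6S)-1,3,5-trimethyl-6-[(2E)-4-oxopent-2-en-2-yl]cyclohexa-2,4-dien-1-yl]-4H-pyran-4-one
Conditions: MoO2(acac)2 (2 mol %), AuCl(PPh3) (2 mol %), AgOTf (2 mol %), toluene, 25 °C
Reagents that add atoms: none
Why: Meyer–Schuster rearrangement moves the oxygen from C7 to C9 through the molybdate ester under neutral conditions, and the E enone (ring carbon trans to acetyl) is favoured because the Z isomer suffers allylic strain between the ring and the acetyl group; C1 and C6 are not involved.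

## Compound list

1 | methyl 2-methyl-3-oxopentanoate | CCC(=O)C(C)C(=O)OC | starting material
2 | N-methoxy-N-methylpropanamide | CCC(=O)N(C)OC | starting material
3 | dilithium dienolate of 1 (dilithium 1-methoxy-2-methylpenta-1,3-diene-1,3-diolate) | CC=C(O[Li])C(C)=C(O[Li])OC | intermediate
4 | methyl 2,4-dimethyl-3,5-dioxoheptanoate (diastereomer and tautomer mixture) | CCC(=O)C(C)C(=O)C(C)C(=O)OC | intermediate
5 | 2-ethyl-6-methoxy-3,5-dimethyl-4H-pyran-4-one | CCc1oc(OC)c(C)c(=O)c1C | intermediate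
6 | prop-2-yn-1-ol | C#CCO | starting material
7 | bromomagnesium (2Z)-3-(bromomagnesio)-2-methylprop-2-en-1-olate | Br[Mg]/C=C(/C)CO[Mg]Br | intermediate
8 | (2Z)-3-iodo-2-methylprop-2-en-1-ol | OC/C(C)=C\I | intermediate
9 | (2Z)-3-iodo-2-methylprop-2-enal | O=C/C(C)=C\I | intermediate
10 | lithium 2-ethylidene-6-methoxy-3,5-dimethyl-2H-pyran-4-olate (lithiated 5) | CC=C1OC(OC)=C(C)C(O[Li])=C1C | intermediate
11 | 2-[(4Z)-3-hydroxy-5-iodo-4-methylpent-4-en-2-yl]-6-methoxy-3,5-dimethyl-4H-pyran-4-one (racemic diastereomer mixture) | COc1oc(C(C)C(O)/C(C)=C\I)c(C)c(=O)c1C | intermediate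
12 | methanesulfonate of 11 | COc1oc(C(C)C(OS(C)(=O)=O)/C(C)=C\I)c(C)c(=O)c1C | intermediate
13 | 2-[(2E,4Z)-5-iodo-4-methylpenta-2,4-dien-2-yl]-6-methoxy-3,5-dimethyl-4H-pyran-4-one | COc1oc(/C(C)=C/C(C)=C\I)c(C)c(=O)c1C | intermediate
14 | pent-3-yn-2-one | CC#CC(C)=O | starting material
15 | chloro[(1Z,3E)-4-(6-methoxy-3,5-dimethyl-4-oxo-4H-pyran-2-yl)-2-methylpenta-1,3-dien-1-yl]magnesium | COc1oc(/C(C)=C/C(C)=C\[Mg]Cl)c(C)c(=O)c1C | intermediate
16 | chloromagnesium alkoxide of the tertiary propargylic alcohol (racemic) | COc1oc(/C(C)=C/C(C)=C\C(C)(O[Mg]Cl)C#CC)c(C)c(=O)c1C | intermediate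
17 | (5Z,7E)-8-(6-methoxy-3,5-dimethyl-4-oxo-4H-pyran-2-yl)-4,6-dimethylnona-5,7-dien-2-yn-4-yl acetate (racemic at C4 of the chain) | COc1oc(/C(C)=C/C(C)=C\C(C)(OC(C)=O)C#CC)c(C)c(=O)c1C | intermediate
18 | (aR,5Z,7E)-8-(6-methoxy-3,5-dimethyl-4-oxo-4H-pyran-2-yl)-4,6-dimethylnona-2,3,5,7-tetraen-2-yl acetate | COc1oc(/C(C)=C/C(C)=C\C(C)=[C@]=C(C)OC(C)=O)c(C)c(=O)c1C | intermediate
19 | (1Z)-1-[(6S)-6-(6-methoxy-3,5-dimethyl-4-oxo-4H-pyran-2-yl)-2,4,6-trimethylcyclohexa-2,4-dien-1-ylidene]ethyl acetate | COc1oc([C@@]2(C)C=C(C)C=C(C)/C2=C(\C)OC(C)=O)c(C)c(=O)c1C | intermediate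
20 | lithium (1Z)-1-[(6S)-6-(6-methoxy-3,5-dimethyl-4-oxo-4H-pyran-2-yl)-2,4,6-trimethylcyclohexa-2,4-dien-1-ylidene]ethanolate | COc1oc([C@@]2(C)C=C(C)C=C(C)/C2=C(\C)O[Li])c(C)c(=O)c1C | intermediate
21 | 2-[(1S,6R)-6-acetyl-1,3,5-trimethylcyclohexa-2,4-dien-1-yl]-6-methoxy-3,5-dimethyl-4H-pyran-4-one | COc1oc([C@@]2(C)C=C(C)C=C(C)[C@H]2C(C)=O)c(C)c(=O)c1C | intermediate
22 | 1-propynylmagnesium bromide | CC#C[Mg]Br | starting material
23 | dichloro(prop-1-yn-1-yl)cerium | CC#C[Ce](Cl)Cl | intermediate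
24 | 2-[(1S,6R)-6-(2-hydroxypent-3-yn-2-yl)-1,3,5-trimethylcyclohexa-2,4-dien-1-yl]-6-methoxy-3,5-dimethyl-4H-pyran-4-one (both carbinol epimers) | COc1oc([C@@]2(C)C=C(C)C=C(C)[C@H]2C(C)(O)C#CC)c(C)c(=O)c1C | intermediate
25 | 2-methoxy-3,5-dimethyl-6-[(1S,6S)-1,3,5-trimethyl-6-[(2E)-4-oxopent-2-en-2-yl]cyclohexa-2,4-dien-1-yl]-4H-pyran-4-one | COc1oc([C@@]2(C)C=C(C)C=C(C)[C@H]2/C(C)=C/C(C)=O)c(C)c(=O)c1C | target

## Step count and risks

Total steps: 10. Longest linear sequence: 8 steps (1, 2, 5, 6, 7, 8, 9, 10) from methyl 2-methyl-3-oxopentanoate; the aldehyde branch (steps 3 and 4) is 2 steps.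

The three steps most likely to fail:

**Step 8 (the new method).** The ion pair may collapse without face selectivity, the cation may isomerise at the Z alkene or cyclise on its own, or the inward/outward preference at the allene terminus may be weak. The fallback uses known chemistry only, sets out from 13 (with 14) and comes back at 21. CuCl/Xantphos-catalysed syn-borylation of ynone 14 with B2pin2 and MeOH gives the boryl enone (3Z)-4-(4,4,5,5-tetramethyl-1,3,2-dioxaborolan-2-yl)pent-3-en-2-one F1. Suzuki coupling of F1 with iodide 13 (Pd(dppf)Cl2, aqueous K3PO4, THF, 40 °C) gives the trienone 2-methoxy-3,5-dimethyl-6-[(2E,4Z,6E)-4,6-dimethyl-8-oxonona-2,4,6-trien-2-yl]-4H-pyran-4-one F2. Heating F2 in toluene at 130 °C brings about the uncatalysed disrotatory 6π closure to the cis ketone as a racemate, that is 21 together with its mirror image 2-[(1R,6S)-6-acetyl-1,3,5-trimethylcyclohexa-2,4-dien-1-yl]-6-methoxy-3,5-dimethyl-4H-pyran-4-one F3. Preparative chromatography on a chiral stationary phase with supercritical CO2 separates 21 from F3, and 21 continues with step 9.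

**Step 7.** The iodine–magnesium exchange may be slow on this dienyl iodide, or the Grignard reagent may attack the pyranone. The fallback builds the carbinol before the pyranone is attached; it sets out from 8 and comes back at 17. Alcohol 8 is converted with n-BuLi and then t-BuLi (Et2O, −78 °C) into lithium (2Z)-3-lithio-2-methylprop-2-en-1-olate F4, which adds to ynone 14 to give dilithium (2Z)-2,4-dimethylhept-2-en-5-yne-1,4-diolate F5. Acetylation in the flask with Ac2O gives (2Z)-2,4-dimethylhept-2-en-5-yne-1,4-diyl diacetate F6. Selective methanolysis of the primary acetate (K2CO3, MeOH, 0 °C) gives (5Z)-7-hydroxy-4,6-dimethylhept-5-en-2-yn-4-yl acetate F7, and MnO2 gives (5Z)-4,6-dimethyl-7-oxohept-5-en-2-yn-4-yl acetate F8. Aldol addition of lithiated pyranone 10 gives (5Z)-7-hydroxy-8-(6-methoxy-3,5-dimethyl-4-oxo-4H-pyran-2-yl)-4,6-dimethylnon-5-en-2-yn-4-yl acetate F9. Mesylation to the methanesulfonate of F9 F10 and DBU elimination give 17.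

**Step 10.** The rearrangement may give an E/Z mixture, or the cationic gold may attack the diene. The fallback replaces the alkyne rearrangement by an oxidative allylic transposition; it sets out from 24 and comes back at 25. Semi-hydrogenation of 24 (H2, Pd on CaCO3 poisoned with Pb(OAc)2, quinoline, EtOAc) gives the propenyl carbinol 2-[(1S,6R)-6-[(3Z)-2-hydroxypent-3-en-2-yl]-1,3,5-trimethylcyclohexa-2,4-dien-1-yl]-6-methoxy-3,5-dimethyl-4H-pyran-4-one F11. Babler–Dauben oxidation of this tertiary allylic alcohol with pyridinium chlorochromate [C5H5NH][CrO3Cl] in CH2Cl2 transposes the oxygen to C9 and gives enone 25.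

## Further compounds

F1 | step 8 | (3Z)-4-(4,4,5,5-tetramethyl-1,3,2-dioxaborolan-2-yl)pent-3-en-2-one | CC(=O)/C=C(\C)B1OC(C)(C)C(C)(C)O1
F2 | step 8 | 2-methoxy-3,5-dimethyl-6-[(2E,4Z,6E)-4,6-dimethyl-8-oxonona-2,4,6-trien-2-yl]-4H-pyran-4-one | COc1oc(/C(C)=C/C(C)=C\C(C)=C\C(C)=O)c(C)c(=O)c1C
F3 | step 8 | 2-[(1R,6S)-6-acetyl-1,3,5-trimethylcyclohexa-2,4-dien-1-yl]-6-methoxy-3,5-dimethyl-4H-pyran-4-one | COc1oc([C@]2(C)C=C(C)C=C(C)[C@@H]2C(C)=O)c(C)c(=O)c1C
F4 | step 7 | lithium (2Z)-3-lithio-2-methylprop-2-en-1-olate | [Li]/C=C(/C)CO[Li]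
F5 | step 7 | dilithium (2Z)-2,4-dimethylhept-2-en-5-yne-1,4-diolate | [Li]OC/C(C)=C\C(C)(O[Li])C#CC
F6 | step 7 | (2Z)-2,4-dimethylhept-2-en-5-yne-1,4-diyl diacetate | CC(=O)OC/C(C)=C\C(C)(OC(C)=O)C#CC
F7 | step 7 | (5Z)-7-hydroxy-4,6-dimethylhept-5-en-2-yn-4-yl acetate | OC/C(C)=C\C(C)(OC(C)=O)C#CC
F8 | step 7 | (5Z)-4,6-dimethyl-7-oxohept-5-en-2-yn-4-yl acetate | O=C/C(C)=C\C(C)(OC(C)=O)C#CC
F9 | step 7 | (5Z)-7-hydroxy-8-(6-methoxy-3,5-dimethyl-4-oxo-4H-pyran-2-yl)-4,6-dimethylnon-5-en-2-yn-4-yl acetate | COc1oc(C(C)C(O)/C(C)=C\C(C)(OC(C)=O)C#CC)c(C)c(=O)c1C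
F10 | step 7 | methanesulfonate of F9 | COc1oc(C(C)C(OS(C)(=O)=O)/C(C)=C\C(C)(OC(C)=O)C#CC)c(C)c(=O)c1C
F11 | step 10 | 2-[(1S,6R)-6-[(3Z)-2-hydroxypent-3-en-2-yl]-1,3,5-trimethylcyclohexa-2,4-dien-1-yl]-6-methoxy-3,5-dimethyl-4H-pyran-4-one | COc1oc([C@@]2(C)C=C(C)C=C(C)[C@H]2C(C)(O)/C=C\C)c(C)c(=O)c1C
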